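(Readings and results come from a simulation with made-up constants; noise was put on by code.)

Beta, the earlier run closest to teal, had lost 22.4% of its two substrates by 2.50 h, and its left-handed substrate had moved from 32.0% to 30.5% since 1.33 h.

| setting | beta | gamma | ochre | teal |
|---|---|---|---|---|
| left-handed substrate | 1 M | 1 M | 1.0 M | 1.0 M |
| right-handed substrate | 1 M | 1 M | 1.0 M | 1.0 M |
| solid reagent | 0.46 M | 0.66 M | 1.10 M | 0.400 M |
| free catalyst | 2 mM | 2 mM | 2.0 mM | 2.0 mM |
| remark | run made earlier | run made earlier |  |  |
| time |  |  | 2.5 h | 2.5 h |

- beta (time / h: right-handed substrate / %, left-handed substrate / %, left-handed product / %): 0.200: 49.3, 45.8, 4.1; 0.417: 48.4, 39.8, 9.9; 0.667: 47.4, 36.2, 14.1; 1.33: 47.2, 32.0, 18.1; 2.50: 47.1, 30.5, 19.4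
- gamma (time / h: right-handed substrate / %, left-handed substrate / %, left-handed product / %): 0.500: 47.8, 35.5, 14.8; 1.00: 46.4, 27.2, 22.3; 1.50: 45.1, 24.1, 25.8; 2.00: 44.7, 23.0, 26.8; 2.50: 45.5, 22.9, 27.3

(standard deviation of a reading: 0.3 percentage points)

- free catalyst is single-handed; left-handed substrate and right-handed substrate are mirror images of each other, charged as a racemate, each of them at the stated concentration
- given per volume of solution although it is solid: solid reagent
- steps under discussion: free catalyst + left-handed substrate <-> catalyst intermediate A; free catalyst + right-handed substrate <-> catalyst intermediate B; partner + catalyst intermediate A -> free catalyst + left-handed product; partner + catalyst intermediate B -> free catalyst + right-handed product; solid reagent <-> partner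
- at the start none of the solid reagent is in solution
- an excess is the difference of the two amounts in percent of their sum
- an excess is below zero if the other one leads

1. which one finishes higher in excess of right-handed substrate over left-handed substrate among what is left of the two ("neither" within 2 percentage points) (ochre / teal / neither)
2. excess of right-handed substrate over left-handed substrate among what is left of the two at the end, ochre
3. excess of right-handed substrate over left-handed substrate among what is left of the two at the end, teal

I called the charged c(solid reagent) over the charged sum of c(left-handed substrate) and c(right-handed substrate) the turnover budget, which for teal is 20.0%. Beta's budget was 23.0%, level with its loss, so I took the solid reagent as the limiting reagent there, one turnover for each unit charged. Teal looks like beta but has a smaller budget, so I expected it to stop lower.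

Beta's end readings also gave the right-handed share of the turnovers, 12.9%. The excess is then one minus twice that share, times the budget, over one minus the budget. For teal I reckoned 18.5%.

Ochre's budget is 55.0%, and with beta's share it would take the left-handed substrate down to 2.12%, whereas beta's share was read with 30.5% of it still there, so I did not carry that share over and gave ochre no figure of my own. I placed it above teal, since budget over remainder is 1.22 for ochre, more than the 0.250 for teal.

The forecast, holding that “each equivalent of solid delivers one turnover”, named ochre, with 65% for ochre and 18% for teal.

The flasks ended with ochre higher, at 63.7% for ochre against 17.8% for teal.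

    free catalyst + left-handed substrate ⇌ catalyst intermediate A (K = 1.40 M⁻¹, k = 6010 M⁻¹ min⁻¹)
    free catalyst + right-handed substrate ⇌ catalyst intermediate B (K = 0.464 M⁻¹, k = 255 M⁻¹ min⁻¹)
    partner + catalyst intermediate A → free catalyst + left-handed product (k = 32.1 M⁻¹ min⁻¹)
    partner + catalyst intermediate B → free catalyst + right-handed product (k = 13.3 M⁻¹ min⁻¹)
    solid reagent ⇌ partner, rate k5*(cs5 - [partner]) while solid is left; crystals form when [partner] > cs5 (solubility = 0.990 M, k = 0.0602 min⁻¹)

In teal the two products together held 19.8% at 2.50 h, level with its budget of 20.0%. The neighbouring flask was ochre with 0.44 M of solid reagent. Its budget is 22.0%, and with beta's share of 12.9% the same reckoning gives an excess of 20.9%. That flask ended with 46.9% right-handed substrate and 3.10% right-handed product, and its excess stood at 19.9%.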